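**Retrosynthetic overview**
1. The target (4-hydroxycolupulone) comes from its tertiary trimethylsilyl ether by Si–O cleavage. The silyl ether comes, in one operation, from a silyl-protected 3-hydroxy-3-prenyl-2H-pyran-2,4-dione and the lithium enolate of methyl 2,2-diprenylacetate. This acylative enol-lactone-to-carbocycle ring transformation forms both ring bonds to the (prenyl)2C–C(=O) unit.
2. Enabling feature: the enol-ester bond O1–C2 of the pyran-2,4-dione ring. C2 is an activated acyl carbon, and its leaving group is the C4–C5–C6 1,3-diketonate, whose central carbon C5 makes the second bond. Ring oxygen O1 ends as the oxygen of the 2-methylpropanoyl group, and the gem-diprenyl ester has no α-hydrogen once the first bond is made.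
3. The pyran-2,4-dione comes from 4-hydroxy-6-isopropyl-3-prenyl-2-pyrone by catalytic asymmetric hydroxylation at C3. This sets the only stereocenter and at the same time converts the unreactive pyrone lactone into the reactive enol lactone.
4. The pyrone comes from methyl acetoacetate by C-prenylation, dianion acylation with an isobutyryl donor and enol lactonisation. The diprenyl ester comes from dimethyl malonate by double prenylation and Krapcho dealkoxycarbonylation.
5. Ring order: the temporary pyranone ring is made first; the six-membered carbocycle of the target is formed second, as the pyranone ring opens.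

Key step: step 8

Assumption: the sense of induction of the catalytic hydroxylation cannot be predicted with certainty for this pyrone, so the route is written for the ligand antipode that gives the (S)-carbinol and the mirror-image ligand is used if the assignment made on the hydroxylated pyrandione shows the opposite sense; β-dicarbonyl compounds are drawn as one tautomer.

**Route**

Step 1
Reactants: 1 dimethyl malonate; 2 1-bromo-3-methylbut-2-ene (prenyl bromide)
Product: 3 dimethyl 2,2-bis(3-methylbut-2-en-1-yl)propanedioate
Conditions: NaH (2.2 equiv), 2 (2.2 equiv), THF/DMF, 0 °C → rt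
Reagents that add atoms: none
Why: twofold malonic ester alkylation (SN2 at the primary allylic bromide), with excess base and bromide driving it to the dialkylated product.

Step 2
Reactants: 3 dimethyl 2,2-bis(3-methylbut-2-en-1-yl)propanedioate
Product: 4 methyl 5-methyl-2-(3-methylbut-2-en-1-yl)hex-4-enoate
Conditions: LiCl (2 equiv), H2O (2 equiv), DMSO, 160 °C
Reagents that add atoms: none
Why: Krapcho dealkoxycarbonylation (chloride dealkylation of one methyl ester, decarboxylation, protonation), which should leave the trisubstituted olefins untouched.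

Step 3
Reactants: 5 methyl acetoacetate; 2 1-bromo-3-methylbut-2-ene
Product: 6 methyl 2-acetyl-5-methylhex-4-enoate
Conditions: NaH (1.0 equiv), THF, 0 °C; then 2 (1.0 equiv), 0 °C → rt
Reagents that add atoms: none
Why: acetoacetic ester C-alkylation of the sodium enolate with a primary allylic bromide; one equivalent of base and bromide limits dialkylation.

Step 4
Reactants: 6 methyl 2-acetyl-5-methylhex-4-enoate; 7 N-methoxy-N,2-dimethylpropanamide
Product: 9 methyl 6-methyl-2-(3-methylbut-2-en-1-yl)-3,5-dioxoheptanoate, via dilithium dienolate 8 (not isolated)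
Conditions: LDA (2.1 equiv), THF, −78 → 0 °C; then 7 (1.05 equiv), −78 → 0 °C; 1 M HCl
Reagents that add atoms: none
Why: Claisen-type γ-acylation of a β-keto ester dianion at its more reactive terminal carbon; the N-methoxy-N-methyl amide gives a stable chelated tetrahedral adduct, so over-addition and proton exchange with the acidic product should not occur before the quench.

Step 5
Reactants: 9 methyl 6-methyl-2-(3-methylbut-2-en-1-yl)-3,5-dioxoheptanoate
Product: 10 4-hydroxy-3-(3-methylbut-2-en-1-yl)-6-(propan-2-yl)-2H-pyran-2-one
Conditions: DBU (1.5 equiv), toluene, 110 °C; then cold 1 M HCl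
Reagents that add atoms: none
Why: base-mediated enol lactonisation of a 3,5-diketo ester (6-exo-trig attack of the C5 enol oxygen on the ester) with loss of methanol, driven by formation of the 4-hydroxy-2-pyrone anion.

Step 6
Reactants: 10 4-hydroxy-3-(3-methylbut-2-en-1-yl)-6-(propan-2-yl)-2H-pyran-2-one
Product: 11 (3S)-3-hydroxy-3-(3-methylbut-2-en-1-yl)-6-(propan-2-yl)-2H-pyran-2,4(3H)-dione
Conditions: Ni(ClO4)2·6H2O (10 mol %), (R,R)-4,6-dibenzofurandiyl-2,2'-bis(4-phenyloxazoline) [(R,R)-DBFOX-Ph] (11 mol %), (±)-trans-3-phenyl-2-(phenylsulfonyl)oxaziridine (1.2 equiv), 4 Å molecular sieves, CH2Cl2, 0 °C → rt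
Reagents that add atoms: (±)-trans-3-phenyl-2-(phenylsulfonyl)oxaziridine, O=S(=O)(c1ccccc1)N1OC1c1ccccc1
Why: catalytic asymmetric α-hydroxylation of a cyclic β-dicarbonyl enol (a hydroxylative dearomatisation of the 4-hydroxy-2-pyrone), in which the pyrone should bind the chiral nickel–bis(oxazoline) complex through the C2 lactone carbonyl and the C4 oxygen so that the ligand shields one face of C3 and oxygen is delivered to the open face to set the (S)-carbinol, while the prenyl olefin should not be epoxidised by an N-sulfonyloxaziridine at room temperature.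

Step 7
Reactants: 11 (3S)-3-hydroxy-3-(3-methylbut-2-en-1-yl)-6-(propan-2-yl)-2H-pyran-2,4(3H)-dione
Product: 12 (3S)-3-(3-methylbut-2-en-1-yl)-6-(propan-2-yl)-3-[(trimethylsilyl)oxy]-2H-pyran-2,4(3H)-dione
Conditions: TMSOTf (1.3 equiv), 2,6-lutidine (2 equiv), CH2Cl2, −78 °C
Reagents that add atoms: trimethylsilyl trifluoromethanesulfonate, C[Si](C)(C)OS(=O)(=O)C(F)(F)F
Why: silyl triflate silylation of a hindered tertiary alcohol under 2,6-lutidine buffering at low temperature, which should leave the enol lactone and the isopropyl γ-position untouched; the stereocenter is not involved.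

Step 8
Reactants: 4 methyl 5-methyl-2-(3-methylbut-2-en-1-yl)hex-4-enoate; 12 (3S)-3-(3-methylbut-2-en-1-yl)-6-(propan-2-yl)-3-[(trimethylsilyl)oxy]-2H-pyran-2,4(3H)-dione
Product: 16 (6S)-5-hydroxy-4-(2-methylpropanoyl)-2,2,6-tris(3-methylbut-2-en-1-yl)-6-[(trimethylsilyl)oxy]cyclohex-4-ene-1,3-dione, via lithium ester enolate 13 (not isolated), via acyclic lithium diketonate 14 (not isolated), via lithium triketonate 15 (not isolated)
Conditions: 4 (1.5 equiv), LDA (1.5 equiv), THF, −78 °C; then 12, −78 → 0 °C; then 23–40 °C; AcOH, 0 °C, pH 4 buffer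
Reagents that add atoms: none
Why: Proposed new method: the tetrasubstituted enolate 13 should add to the lactone carbonyl C2 of 12, whose tetrahedral adduct collapses irreversibly because the enol-ester bond O1–C2 expels O1 as the C4–C5–C6 1,3-diketonate 14 (first bond, ring ketone to the gem-diprenyl carbon); the central carbon C5 of that diketonate then attacks the methyl ester, which has no α-hydrogen and so stays electrophilic, closing the carbocycle (second bond) with loss of methoxide, which deprotonates the new β-triketone to 15 and makes the sequence irreversible. The closest known reaction types are the Fujimoto–Belleau annulation of enol lactones with carbanions for the ring opening and the Lacey–Dieckmann closure of a 1,3-dicarbonyl anion onto an ester for the ring closure. The six-membered ring closes by a 6-(enolendo)-exo-trig Claisen condensation. No new stereocenter is formed: the quaternary carbinol carbon set in step 6 is not enolisable and is not a bond-forming atom, and its silyl ether blocks the α-ketol shift and the 5-exo lactonisation onto the ester that a free alkoxide would allow. The selectivity needed is attack at the lactone carbonyl rather than at the C4 ketone, at C6 or at the isopropyl methine hydrogen; addition to C4 is a reversible aldol, C6 is fully substituted and more hindered, and low temperature disfavours the slow deprotonation of a tertiary vinylogous C–H.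

Step 9
Reactants: 16 (6S)-5-hydroxy-4-(2-methylpropanoyl)-2,2,6-tris(3-methylbut-2-en-1-yl)-6-[(trimethylsilyl)oxy]cyclohex-4-ene-1,3-dione
Product: 17 (6S)-5,6-dihydroxy-4-(2-methylpropanoyl)-2,2,6-tris(3-methylbut-2-en-1-yl)cyclohex-4-ene-1,3-dione
Conditions: Et3N·3HF (3 equiv), THF, 0 °C; pH 4 buffer work-up
Reagents that add atoms: none
Why: fluoride cleavage of the tertiary trimethylsilyl ether under nearly neutral conditions, which should spare the acid-sensitive prenyl/enol pairs and avoid base-induced α-ketol ring contraction; the stereocenter is not involved.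

**Compound list**
1 | dimethyl malonate | COC(=O)CC(=O)OC | starting material
2 | 1-bromo-3-methylbut-2-ene | CC(C)=CCBr | starting material
3 | dimethyl 2,2-bis(3-methylbut-2-en-1-yl)propanedioate | COC(=O)C(CC=C(C)C)(CC=C(C)C)C(=O)OC | intermediate
4 | methyl 5-methyl-2-(3-methylbut-2-en-1-yl)hex-4-enoate | COC(=O)C(CC=C(C)C)CC=C(C)C | intermediate
5 | methyl acetoacetate | CC(=O)CC(=O)OC | starting material
6 | methyl 2-acetyl-5-methylhex-4-enoate | CC(=O)C(CC=C(C)C)C(=O)OC | intermediate
7 | N-methoxy-N,2-dimethylpropanamide | CC(C)C(=O)N(C)OC | starting material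
8 | dilithium dienolate of 6 | C=C(O[Li])C(CC=C(C)C)=C(O[Li])OC | intermediate
9 | methyl 6-methyl-2-(3-methylbut-2-en-1-yl)-3,5-dioxoheptanoate | COC(=O)C(CC=C(C)C)C(=O)CC(=O)C(C)C | intermediate
10 | 4-hydroxy-3-(3-methylbut-2-en-1-yl)-6-(propan-2-yl)-2H-pyran-2-one | CC(C)C1=CC(O)=C(CC=C(C)C)C(=O)O1 | intermediate
11 | (3S)-3-hydroxy-3-(3-methylbut-2-en-1-yl)-6-(propan-2-yl)-2H-pyran-2,4(3H)-dione | CC(C)C1=CC(=O)[C@@](O)(CC=C(C)C)C(=O)O1 | intermediate
12 | (3S)-3-(3-methylbut-2-en-1-yl)-6-(propan-2-yl)-3-[(trimethylsilyl)oxy]-2H-pyran-2,4(3H)-dione | CC(C)C1=CC(=O)[C@@](O[Si](C)(C)C)(CC=C(C)C)C(=O)O1 | intermediate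
13 | lithium enolate of 4 | COC(O[Li])=C(CC=C(C)C)CC=C(C)C | intermediate
14 | lithium enolate of methyl (4S)-8-methyl-2,2,4-tris(3-methylbut-2-en-1-yl)-3,5,7-trioxo-4-[(trimethylsilyl)oxy]nonanoate | CC(C)C(O[Li])=CC(=O)[C@@](O[Si](C)(C)C)(CC=C(C)C)C(=O)C(CC=C(C)C)(CC=C(C)C)C(=O)OC | intermediate
15 | lithium salt of 16 | CC(C)=CCC1(CC=C(C)C)C(=O)C(C(=O)C(C)C)=C(O[Li])[C@@](O[Si](C)(C)C)(CC=C(C)C)C1=O | intermediate
16 | (6S)-5-hydroxy-4-(2-methylpropanoyl)-2,2,6-tris(3-methylbut-2-en-1-yl)-6-[(trimethylsilyl)oxy]cyclohex-4-ene-1,3-dione | CC(C)=CCC1(CC=C(C)C)C(=O)C(C(=O)C(C)C)=C(O)[C@@](O[Si](C)(C)C)(CC=C(C)C)C1=O | intermediate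
17 | (6S)-5,6-dihydroxy-4-(2-methylpropanoyl)-2,2,6-tris(3-methylbut-2-en-1-yl)cyclohex-4-ene-1,3-dione | CC(C)=CCC1(CC=C(C)C)C(=O)C(C(=O)C(C)C)=C(O)[C@@](O)(CC=C(C)C)C1=O | target

**Step count and risks**
Total step count: 9. Longest linear sequence: 7 steps (steps 3, 4, 5, 6, 7, 8, 9).

Steps most likely to fail:

1. Step 8 (Proposed new method). The hindered enolate 13 may act as a base toward the isopropyl methine of 12 (vinylogous deprotonation) or add too slowly to the lactone carbonyl next to the quaternary carbon, and the second closure may stall after the first bond. Fallback with known chemistry: the ring transformation is given up and the carbocycle is taken from an aromatic ring. The fallback sets out from 2 and commercial 2-methyl-1-(2,4,6-trihydroxyphenyl)propan-1-one. Threefold C-prenylation with 2 (NaOMe, MeOH, 0 °C) should proceed through the monoprenyl compound 1-[2,4,6-trihydroxy-3-(3-methylbut-2-en-1-yl)phenyl]-2-methylpropan-1-one F1 and the diprenyl compound 1-[2,4,6-trihydroxy-3,5-bis(3-methylbut-2-en-1-yl)phenyl]-2-methylpropan-1-one F2 to the dearomatised 3,5-dihydroxy-2-(2-methylpropanoyl)-4,6,6-tris(3-methylbut-2-en-1-yl)cyclohexa-2,4-dien-1-one F3 in one flask. F1 and F2 need not be isolated. The prenyl-bearing enol carbon C4 of F3 is then hydroxylated with the oxaziridine of step 6 and the chiral nickel–DBFOX-Ph catalyst of whichever sense gives (6S)-17 (the same reaction type on a cyclic 2-substituted 1,3-dicarbonyl compound, with chromatography on a chiral stationary phase if the enantiomeric purity has to be raised). The route is rejoined at 17.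

2. Step 6. The nearly planar pyrone chelate may give poor facial selectivity, or the sense of induction may be opposite to the one assumed. Fallback by resolution instead of asymmetric catalysis, setting out from 10: hydroxylation with the same oxaziridine and Et3N in CH2Cl2 without the chiral catalyst should give racemic 3-hydroxy-3-(3-methylbut-2-en-1-yl)-6-(propan-2-yl)-2H-pyran-2,4(3H)-dione F4 without control of configuration. Silylation of F4 as in step 7 should give racemic 3-(3-methylbut-2-en-1-yl)-6-(propan-2-yl)-3-[(trimethylsilyl)oxy]-2H-pyran-2,4(3H)-dione F5 in the same way. Preparative chromatography of F5 on a chiral stationary phase (cellulose tris(3,5-dimethylphenylcarbamate), supercritical CO2/2-propanol) gives the (S)-enantiomer, and the route is rejoined at 12.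

3. Step 4. The second deprotonation of the α-substituted acetoacetate may be incomplete, so that the amide meets monoanion or free LDA and conversion stays low. Fallback with the prenyl group introduced after pyrone formation, setting out from 5: LDA (2.1 equiv, THF, −78 → 0 °C) should convert 5 into the dilithium dienolate of methyl acetoacetate F6 in the flask, and acylation of F6 with 7 should give methyl 6-methyl-3,5-dioxoheptanoate F7 after acidic work-up. DBU in toluene at 110 °C should close F7 to 4-hydroxy-6-(propan-2-yl)-2H-pyran-2-one F8 with loss of methanol. Tsuji–Trost C3-allylation of F8 with 2 (Pd(PPh3)4, Et3N, THF, rt; attack at the unsubstituted allyl terminus) rejoins the route at 10.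

Further compounds
F1 | step 8 | 1-[2,4,6-trihydroxy-3-(3-methylbut-2-en-1-yl)phenyl]-2-methylpropan-1-one | CC(C)C(=O)c1c(O)cc(O)c(CC=C(C)C)c1O
F2 | step 8 | 1-[2,4,6-trihydroxy-3,5-bis(3-methylbut-2-en-1-yl)phenyl]-2-methylpropan-1-one | CC(C)C(=O)c1c(O)c(CC=C(C)C)c(O)c(CC=C(C)C)c1O
F3 | step 8 | 3,5-dihydroxy-2-(2-methylpropanoyl)-4,6,6-tris(3-methylbut-2-en-1-yl)cyclohexa-2,4-dien-1-one (colupulone) | CC(C)C(=O)C1=C(O)C(CC=C(C)C)=C(O)C(CC=C(C)C)(CC=C(C)C)C1=O
F4 | step 6 | racemic 3-hydroxy-3-(3-methylbut-2-en-1-yl)-6-(propan-2-yl)-2H-pyran-2,4(3H)-dione | CC(C)C1=CC(=O)C(O)(CC=C(C)C)C(=O)O1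
F5 | step 6 | racemic 3-(3-methylbut-2-en-1-yl)-6-(propan-2-yl)-3-[(trimethylsilyl)oxy]-2H-pyran-2,4(3H)-dione | CC(C)C1=CC(=O)C(O[Si](C)(C)C)(CC=C(C)C)C(=O)O1
F6 | step 4 | dilithium dienolate of methyl acetoacetate | C=C(O[Li])C=C(O[Li])OC
F7 | step 4 | methyl 6-methyl-3,5-dioxoheptanoate | COC(=O)CC(=O)CC(=O)C(C)C
F8 | step 4 | 4-hydroxy-6-(propan-2-yl)-2H-pyran-2-one | CC(C)C1=CC(O)=CC(=O)O1
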